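**Plan**
- **Numbering and enabling feature:** the benzene ring is C1 (bears the chain C7H2–C8H2–C9O2R), C2 (OH), C3 (OMe), C4 (OH), C5 (H), C6 (H). The four substituted carbons C1–C4 carry the C,O,O,O pattern of a doubly enolised 2-methoxy-3-oxo ester. C5 and C6 are bare, which corresponds to an acetylene.
- **Cuts, in retrosynthetic order:** the O–alkyl bond of the C9 ester; a carboxyl added back at C5 as a traceless activator; the ring bonds C1–C6 and C4–C5 (diene plus propiolate); the C2–C3 bond (methoxyacetate enolate plus glutaric half-ester chloride).
- **Forward order:** C2–C3 acylation, double O-silylation to the diene, closure of the only ring by (4+2) benzannulation, cleavage of both methyl esters, loss of the C5 carboxyl, and attachment of the C18 chain last.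
- **Stereochemistry:** the target has no stereocentre and no double-bond geometry. Only the Z geometry of the C1=C2 enol ether in the diene matters, and only for reactivity. All transient sp3 centres are erased on aromatisation.

Key step: step 3

Remark: keto diester 4 is racemic at a labile centre, cycloadduct 8 is a diastereomer mixture, and the ketene acetal geometry of 6 is left open. None of these elements reaches the target, so they are drawn without configuration.

Step 1
Reactants: 1 methyl methoxyacetate; 2 methyl 5-chloro-5-oxopentanoate
Product: 4 dimethyl 2-methoxy-3-oxoheptanedioate, via lithium enolate 3 (not isolated)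
Conditions: LiN(iPr)2 (2.0 equiv), 1 (2.1 equiv), THF, −78 °C; then 2 (1.0 equiv), −78 °C; 1 M aq HCl quench
Reagents that add atoms: none
Why: Crossed Claisen-type C-acylation of an ester lithium enolate, in which the acid chloride outruns both ester groups as electrophile at −78 °C and the second equivalent of enolate absorbs the acidic proton of the β-keto ester as it forms; the new C3 centre is labile and is flattened in step 2.

Step 2
Reactants: 4 dimethyl 2-methoxy-3-oxoheptanedioate
Product: 6 methyl (4Z)-6,7-dimethoxy-5,7-bis(trimethylsilyloxy)hepta-4,6-dienoate, via monosilyl enol ether 5 (not isolated)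
Conditions: Me3SiOSO2CF3 (2.3 equiv), Et3N (3.0 equiv), Et2O, 0 °C to rt, argon; salt layer removed, volatiles stripped, used crude
Reagents that add atoms: trimethylsilyl trifluoromethanesulfonate, C[Si](C)(C)OS(=O)(=O)C(F)(F)F
Why: Soft enolisation with a silyl triflate and a tertiary amine, the usual one-pot double O-silylation of 1,3-dicarbonyl compounds: the acidic C3–H goes first to give 5, whose push–pull ester carbonyl is far more Lewis basic than the isolated C9 ester and so takes the second silyl group while Et3N removes the vinylogously acidified C1–H, with the chain settling trans to the bulky ketene acetal (Z enol ether).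

Step 3
Reactants: 6 methyl (4Z)-6,7-dimethoxy-5,7-bis(trimethylsilyloxy)hepta-4,6-dienoate; 7 methyl propiolate
Product: 9 methyl 2,4-dihydroxy-3-methoxy-5-(3-methoxy-3-oxopropyl)benzoate, via cyclohexa-1,4-diene cycloadduct 8 (not isolated)
Conditions: 7 (3 equiv), toluene, 90 °C, sealed vessel, argon; then 1 M aq HCl–THF, rt
Reagents that add atoms: none
Why: This is a normal-electron-demand Diels–Alder reaction run as a strongly asynchronous (4+2) process: C1 of 6, which is the β-carbon of the C2 silyl enol ether and the vinylogous terminus of the C4 ketene acetal, attacks the unsubstituted alkyne carbon of 7 (C1–C6 bond), and the developing allenolate carbon then closes on the silyloxy(methoxy)carbenium carbon C4 (C4–C5 bond). The closest known reaction type is the cycloaddition of 1-alkoxy-1,3-bis(silyloxy)buta-1,3-dienes with acetylenic esters to give 2,4-dihydroxybenzoates, and here the diene only carries an extra 2-methoxy group and a 4-alkyl chain. The single six-membered carbocycle closes in the intermolecular four-plus-two-atom mode (C1–C4 from 6, C5–C6 from 7), which in the stepwise limit is a 6-exo-trig attack of C5 on C4. Cycloadduct 8 is a 1,4-diene with a mixed silyl methyl ketal at C4 and a hydrogen at C1, so aqueous acid strips silicon, the hemiketal expels methanol, and the dienone enolises through C1–H to the resorcinol 9. The two stereocentres of 8 (C1 and C4) need no control because both become sp2 carbons. The selectivity required is regiochemical, and it is secured because three oxygen donors (two on C4, one on C2) polarise the diene toward C1 and outweigh the single opposing C3 methoxy group, the terminal alkyne carbon is both the electrophilic and the unhindered one, and the Z enol ether holds the chain on the outside of the s-cis diene so that C1 stays accessible.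

Step 4
Reactants: 9 methyl 2,4-dihydroxy-3-methoxy-5-(3-methoxy-3-oxopropyl)benzoate
Product: 10 5-(2-carboxyethyl)-2,4-dihydroxy-3-methoxybenzoic acid
Conditions: NaOH (8 equiv), degassed H2O–MeOH 3:1, reflux, N2; then 2 M aq HCl to pH 1, 0 °C
Reagents that add atoms: sodium hydroxide, [Na+].[OH-]
Why: Ester saponification by acyl–oxygen cleavage, in which the aliphatic ester falls quickly while the hydrogen-bonded, phenoxide-deactivated benzoate needs excess base and reflux, conditions that the aryl methyl ether tolerates and that are kept oxygen-free to protect the electron-rich phenoxide.

Step 5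
Reactants: 10 5-(2-carboxyethyl)-2,4-dihydroxy-3-methoxybenzoic acid
Product: 11 3-(2,4-dihydroxy-3-methoxyphenyl)propanoic acid
Conditions: 1 M aq HCl–1,4-dioxane 1:1, reflux, N2
Reagents that add atoms: none
Why: Protodecarboxylation of a 2,4-dihydroxybenzoic acid by ipso protonation: C5 is ortho to the C4 hydroxyl and para to the C2 hydroxyl, so the arenium ion forms readily and sheds CO2, whereas the aliphatic C9 carboxyl has no such pathway and the water-rich medium works against dehydration to the six-membered lactone.

Step 6
Reactants: 11 3-(2,4-dihydroxy-3-methoxyphenyl)propanoic acid; 12 octadecan-1-ol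
Product: 13 octadecyl 3-(2,4-dihydroxy-3-methoxyphenyl)propanoate
Conditions: PPh3 (1.15 equiv), diisopropyl azodicarboxylate (DIAD, 1.15 equiv), 12 (1.0 equiv), THF, 0 °C to rt
Reagents that add atoms: none
Why: Mitsunobu esterification: the primary alcohol is activated as its alkoxyphosphonium ion and displaced by the carboxylate, the only group of 11 acidic enough to protonate the betaine, so both phenols should stay free, and because the acyl carbon is never activated and neither acid nor heat is applied, the C2 hydroxyl has no opening to close the lactone.

**Compound list**
1 | methyl methoxyacetate | COCC(=O)OC | starting material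
2 | methyl 5-chloro-5-oxopentanoate | COC(=O)CCCC(=O)Cl | starting material
3 | lithium 1,2-dimethoxyethenolate (lithium enolate of 1) | COC=C([O-])OC.[Li+] | intermediate
4 | dimethyl 2-methoxy-3-oxoheptanedioate (racemic, labile centre) | COC(=O)C(OC)C(=O)CCCC(=O)OC | intermediate
5 | dimethyl 2-methoxy-3-(trimethylsilyloxy)hept-2-enedioate | COC(=O)C(OC)=C(CCCC(=O)OC)O[Si](C)(C)C | intermediate
6 | methyl (4Z)-6,7-dimethoxy-5,7-bis(trimethylsilyloxy)hepta-4,6-dienoate | COC(=O)CC/C=C(\O[Si](C)(C)C)C(OC)=C(OC)O[Si](C)(C)C | intermediate
7 | methyl propiolate | C#CC(=O)OC | starting material
8 | methyl 5,6-dimethoxy-3-(3-methoxy-3-oxopropyl)-4,6-bis(trimethylsilyloxy)cyclohexa-1,4-diene-1-carboxylate (diastereomer mixture) | COC(=O)CCC1C=C(C(=O)OC)C(OC)(O[Si](C)(C)C)C(OC)=C1O[Si](C)(C)C | intermediate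
9 | methyl 2,4-dihydroxy-3-methoxy-5-(3-methoxy-3-oxopropyl)benzoate | COC(=O)CCc1cc(C(=O)OC)c(O)c(OC)c1O | intermediate
10 | 5-(2-carboxyethyl)-2,4-dihydroxy-3-methoxybenzoic acid | OC(=O)CCc1cc(C(=O)O)c(O)c(OC)c1O | intermediate
11 | 3-(2,4-dihydroxy-3-methoxyphenyl)propanoic acid | OC(=O)CCc1ccc(O)c(OC)c1O | intermediate
12 | octadecan-1-ol | CCCCCCCCCCCCCCCCCCO | starting material
13 | octadecyl 3-(2,4-dihydroxy-3-methoxyphenyl)propanoate | CCCCCCCCCCCCCCCCCCOC(=O)CCc1ccc(O)c(OC)c1O | target

Total step count: 6. Longest linear sequence: 6 steps (from 1 or 2 to 13).

**Steps most likely to fail**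

**Step 3.**
- **Risk:** both diene termini are substituted, so the cycloaddition may be slow enough for several side processes to compete. These are thermal silyl migration or adventitious hydrolysis of 6, conjugate addition that stops before ring closure, and partial loss of silanol instead of methanol from the C4 ketal.
- **Fallback (from 7, back at 11):** the arene is bought rather than built, and 7 supplies C7–C8–C9 instead of C5–C6. A Pechmann-type condensation of 7 with purchased 2-methoxybenzene-1,3-diol F1 (ZnCl2, 1,4-dioxane, 100 °C) should give 7-hydroxy-8-methoxy-2H-chromen-2-one F2. The two positions of F1 that are ortho to one hydroxyl and para to the other are equivalent, so no regiochemical question arises. Hydrogenation of F2 over Pd/C in 1 M aq NaOH then saturates the C7=C8 bond and opens the pyranone, whichever comes first. Cold acidification to pH 2 releases 11.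

**Step 2.**
- **Risk:** the second silylation may stall, silylation may spill over to the distal C9 ester, and the moisture-sensitive diene may decay during handling.
- **Fallback (from 4, back at 9):** the need for site selection is removed rather than enforced. Keto diester 4 is silylated once with Me3SiCl/Et3N, and enol ether 5 is this time isolated. Hard kinetic enolisation with LiN(iPr)2 (2.2 equiv) and Me3SiCl in THF at −78 °C then silylates both C1–H and the C9 ester on purpose. This gives (4Z)-1,6,7-trimethoxy-1,5,7-tris(trimethylsilyloxy)hepta-1,4,6-triene F3. Its isolated C8=C9 ketene acetal is not part of a diene and should remain a spectator toward 7. The acidic work-up of the cycloaddition returns it to the methyl ester, so 9 is reached.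

**Step 5.**
- **Risk:** ipso protonation may be slow and force long heating. During that time the hydroxy acid may dehydrate to its six-membered lactone, so a mixture of open and closed forms would reach the Mitsunobu step.
- **Fallback (from 10, back at 13):** the ring closure is driven to completion and then used. Heating 10 in diphenyl ether at about 200 °C under N2 expels CO2 and water together and should give only 7-hydroxy-8-methoxychroman-2-one F4. Alcohol 12 is converted with NaH in THF into sodium octadecan-1-olate F5 (2.2 equiv, the first equivalent being spent on the C4 phenol). F5 opens the aryl ester of F4 at 0 °C, and release of a phenoxide makes this acyl transfer downhill. A cold dilute HCl quench then gives 13 directly, bypassing 11 and step 6.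

**Further compounds**
F1 | step 3 | 2-methoxybenzene-1,3-diol (purchased) | COc1c(O)cccc1O
F2 | step 3 | 7-hydroxy-8-methoxy-2H-chromen-2-one | COc1c(O)ccc2ccc(=O)oc12
F3 | step 2 | (4Z)-1,6,7-trimethoxy-1,5,7-tris(trimethylsilyloxy)hepta-1,4,6-triene | COC(O[Si](C)(C)C)=CC/C=C(\O[Si](C)(C)C)C(OC)=C(OC)O[Si](C)(C)C
F4 | step 5 | 7-hydroxy-8-methoxychroman-2-one | COc1c(O)ccc2CCC(=O)Oc12
F5 | step 5 | sodium octadecan-1-olate | CCCCCCCCCCCCCCCCCC[O-].[Na+]
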